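**Retrosynthetic overview**
1. Target ⇒ global desilylation and acylation of the C15 alcohol with O‑silyl sarracinic acid ⇒ 15‑hydroxy‑6‑silyloxy germacranolide core.
2. Core ⇒ one operation that closes both rings: the C7–C8 bond of the ten‑membered carbocycle by intramolecular allylboration, and the γ‑lactone by collapse of the resulting borate onto the methyl ester.
3. Acyclic allylboronate–aldehyde ⇒ γ‑silyloxy ynoate (syn hydroalumination/borylmethylation); the C6 carbinol comes from catalytic asymmetric propiolate addition to an enal.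
4. Enal chain ⇒ B‑alkyl Suzuki union of a dienol (carboalumination of but‑3‑yn‑1‑ol) with a (Z)‑iodobutenol (from but‑2‑yne‑1,4‑diol).
5. Ring order: no ring is pre‑formed; carbocycle and lactone arise together in the key step.

Assumption: the (S,S)‑ProPhenol antipode is taken as the one giving the 6R carbinol from this enal (if the sense proves opposite, the mirror‑image ligand is used); locants C1–C15 follow germacranolide numbering (lactone carbonyl C12, exocyclic methylene C13).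

**Step 1**
Reactants: 1 but‑3‑yn‑1‑ol; 2 bromoethene
Product: 4 (3E)‑3‑methylhexa‑3,5‑dien‑1‑ol, via alkenylalane 3 (not isolated)
Conditions: AlMe3 (3 equiv), Cp2ZrCl2 (25 mol %), CH2Cl2, 0 °C → rt; then 2, ZnCl2, Pd(PPh3)4 (3 mol %), THF, rt
Reagents that add atoms: trimethylaluminium, C[Al](C)C
Why: Zirconium‑catalysed Negishi carboalumination adds methyl and aluminium syn across the alkyne (methyl to the internal carbon), and palladium‑catalysed Negishi coupling of the alkenylalane with vinyl bromide proceeds with retention, fixing the C1=C10 E geometry.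

**Step 2**
Reactants: 5 but‑2‑yne‑1,4‑diol
Product: 6 4‑[(4‑methoxyphenyl)methoxy]but‑2‑yn‑1‑ol
Conditions: NaH (1 equiv), 4‑methoxybenzyl chloride (1 equiv), diol in excess (3 equiv), DMF/THF, 0 °C → rt
Reagents that add atoms: 4‑methoxybenzyl chloride, COc1ccc(CCl)cc1
Why: Williamson etherification with the diol in excess gives mainly the mono‑PMB ether.

**Step 3**
Reactants: 6 4‑[(4‑methoxyphenyl)methoxy]but‑2‑yn‑1‑ol
Product: 7 (2Z)‑3‑iodo‑4‑[(4‑methoxyphenyl)methoxy]but‑2‑en‑1‑ol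
Conditions: NaAlH2(OCH2CH2OMe)2, THF, 0 °C → rt; then I2, −78 → 0 °C
Reagents that add atoms: iodine, II
Why: The free propargylic alkoxide directs trans‑hydroalumination (hydride to the proximal carbon, aluminium to the distal carbon), and iodinolysis with retention gives the Z‑vinyl iodide with iodine on the future C4.

**Step 4**
Reactants: 4 (3E)‑3‑methylhexa‑3,5‑dien‑1‑ol; 7 (2Z)‑3‑iodo‑4‑[(4‑methoxyphenyl)methoxy]but‑2‑en‑1‑ol
Product: 9 (2E,6E)‑3‑{[(4‑methoxyphenyl)methoxy]methyl}‑7‑methylnona‑2,6‑diene‑1,9‑diol, via B‑alkyl‑9‑BBN borane 8 (not isolated)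
Conditions: 9‑BBN (2.2 equiv), THF, 0 °C → rt; then 7, PdCl2(dppf) (5 mol %), AsPh3, Cs2CO3, DMF/H2O, rt
Reagents that add atoms: none
Why: 9‑BBN hydroborates the terminal vinyl group anti‑Markovnikov, and the B‑alkyl Suzuki–Miyaura coupling proceeds with retention at the vinyl iodide, so the new C3 chain is cis to C6 as the target requires.

**Step 5**
Reactants: 9 (2E,6E)‑3‑{[(4‑methoxyphenyl)methoxy]methyl}‑7‑methylnona‑2,6‑diene‑1,9‑diol
Product: 10 (2E,6E)‑9‑hydroxy‑3‑{[(4‑methoxyphenyl)methoxy]methyl}‑7‑methylnona‑2,6‑dienal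
Conditions: MnO2 (excess), CH2Cl2, rt
Reagents that add atoms: none
Why: MnO2 oxidises only the allylic alcohol, and the neutral heterogeneous conditions preserve the alkene geometry.

**Step 6**
Reactants: 10 (2E,6E)‑9‑hydroxy‑3‑{[(4‑methoxyphenyl)methoxy]methyl}‑7‑methylnona‑2,6‑dienal; 11 methyl prop‑2‑ynoate
Product: 12 methyl (4R,5E,9E)‑4,12‑dihydroxy‑6‑{[(4‑methoxyphenyl)methoxy]methyl}‑10‑methyldodeca‑5,9‑dien‑2‑ynoate
Conditions: (S,S)‑ProPhenol (20 mol %), Me2Zn (4 equiv), toluene, 4 °C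
Reagents that add atoms: none
Why: Dinuclear zinc–ProPhenol asymmetric alkynylation (Trost alkynylation) adds the zinc propiolate to one enantioface of the enal, setting C6 as R under catalyst control.

**Step 7**
Reactants: 12 methyl (4R,5E,9E)‑4,12‑dihydroxy‑6‑{[(4‑methoxyphenyl)methoxy]methyl}‑10‑methyldodeca‑5,9‑dien‑2‑ynoate
Product: 13 methyl (4R,5E,9E)‑6‑{[(4‑methoxyphenyl)methoxy]methyl}‑10‑methyl‑4,12‑bis(triethylsilyloxy)dodeca‑5,9‑dien‑2‑ynoate
Conditions: TESOTf (2.5 equiv), 2,6‑lutidine, CH2Cl2, −78 °C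
Reagents that add atoms: triethylsilyl triflate, CC[Si](CC)(CC)OS(=O)(=O)C(F)(F)F
Why: Standard silylation blocks the C6 oxygen (which would otherwise lactonise once it is cis to the ester) and turns the primary alcohol into a latent aldehyde.

**Step 8**
Reactants: 13 methyl (4R,5E,9E)‑6‑{[(4‑methoxyphenyl)methoxy]methyl}‑10‑methyl‑4,12‑bis(triethylsilyloxy)dodeca‑5,9‑dien‑2‑ynoate; 14 2‑(iodomethyl)‑4,4,5,5‑tetramethyl‑1,3,2‑dioxaborolane
Product: 16 methyl (2Z,4R,5E,9E)‑6‑{[(4‑methoxyphenyl)methoxy]methyl}‑10‑methyl‑2‑[(4,4,5,5‑tetramethyl‑1,3,2‑dioxaborolan‑2‑yl)methyl]‑4,12‑bis(triethylsilyloxy)dodeca‑2,5,9‑trienoate, via alpha‑aluminio enoate 15 (not isolated)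
Conditions: i‑Bu2AlH (1.2 equiv), HMPA, THF, 0 °C; then 14, 0 °C → rt
Reagents that add atoms: none
Why: Syn conjugate hydroalumination of the ynoate (hydride to C7, aluminium to C11) and alkylation of the alpha‑aluminio enoate with retention give the 2‑alkoxycarbonyl allylboronate with H7 cis to CH2B and C6 cis to the ester, the geometry needed for anti‑selective allyl transfer.

**Step 9**
Reactants: 16 methyl (2Z,4R,5E,9E)‑6‑{[(4‑methoxyphenyl)methoxy]methyl}‑10‑methyl‑2‑[(4,4,5,5‑tetramethyl‑1,3,2‑dioxaborolan‑2‑yl)methyl]‑4,12‑bis(triethylsilyloxy)dodeca‑2,5,9‑trienoate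
Product: 17 methyl (2Z,4R,5E,9E)‑6‑{[(4‑methoxyphenyl)methoxy]methyl}‑10‑methyl‑12‑oxo‑2‑[(4,4,5,5‑tetramethyl‑1,3,2‑dioxaborolan‑2‑yl)methyl]‑4‑(triethylsilyloxy)dodeca‑2,5,9‑trienoate
Conditions: (COCl)2, DMSO, CH2Cl2, −78 → −35 °C; then Et3N, −78 → 0 °C; used at once
Reagents that add atoms: none
Why: Under Swern conditions a primary triethylsilyl ether is oxidised directly to the aldehyde while the secondary one survives, and the weakly nucleophilic 2‑alkoxycarbonyl allylboronate does not react at low temperature.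

**Step 10 (key step)**
Reactants: 17 methyl (2Z,4R,5E,9E)‑6‑{[(4‑methoxyphenyl)methoxy]methyl}‑10‑methyl‑12‑oxo‑2‑[(4,4,5,5‑tetramethyl‑1,3,2‑dioxaborolan‑2‑yl)methyl]‑4‑(triethylsilyloxy)dodeca‑2,5,9‑trienoate
Product: 19 (6R,7R,8S)‑15‑[(4‑methoxyphenyl)methoxy]‑6‑(triethylsilyloxy)germacra‑1(10)E,4,11(13)‑trien‑12,8‑olide [C3 cis to C6 at C4=C5; 6α‑O; 7α‑H; 8β‑H; trans‑fused lactone], via macrocyclic pinacol borate 18 (not isolated)
Conditions: Sc(OTf)3 (20 mol %), toluene, 0.002 M (slow addition of 17), −40 °C → rt; then PPTS (20 mol %), rt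
Reagents that add atoms: none
Why: Proposed new method: intramolecular Lewis‑acid‑catalysed allylboration through a closed six‑membered chair (carbonyl oxygen on boron, C9 and C6 equatorial, C6 trans to the CH2B carbon) forms the C7–C8 bond and hence the ten‑membered ring with 7,8‑anti topology, and the borate then acylates itself on the methyl ester to close the trans‑fused lactone in the same flask; 1,3‑allylic strain against the cis ester holds H6 in the alkene plane, so the aldehyde, tethered through C5, adds to the C7 face that carries C5 and is anti to the OTES group, which translates 6R into the 7α‑H, 8β‑H arrangement of the target; the closest known reactions are the intermolecular Sc(OTf)3‑catalysed tandem allylboration–lactonisation of 2‑alkoxycarbonyl allylboronates and CrCl2‑mediated macrocyclic Barbier closures of germacranolides.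

**Step 11**
Reactants: 19 (6R,7R,8S)‑15‑[(4‑methoxyphenyl)methoxy]‑6‑(triethylsilyloxy)germacra‑1(10)E,4,11(13)‑trien‑12,8‑olide
Product: 20 (6R,7R,8S)‑15‑hydroxy‑6‑(triethylsilyloxy)germacra‑1(10)E,4,11(13)‑trien‑12,8‑olide
Conditions: DDQ (1.2 equiv), CH2Cl2/pH 7 buffer, 0 °C
Reagents that add atoms: none
Why: Oxidative PMB cleavage by electron transfer to DDQ is selective for the electron‑rich benzyl ether and leaves the silyl ether, the alkenes and the alpha‑methylene lactone intact.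

**Step 12**
Reactants: 21 (E)‑but‑2‑enal
Product: 22 (2Z)‑2‑iodobut‑2‑enal
Conditions: I2, K2CO3, DMAP (20 mol %), THF/H2O, rt
Reagents that add atoms: iodine, II
Why: DMAP‑catalysed alpha‑iodination (conjugate addition, iodination of the enolate, elimination) gives the Z‑2‑iodo enal with methyl cis to iodine.

**Step 13**
Reactants: 22 (2Z)‑2‑iodobut‑2‑enal
Product: 23 (2Z)‑2‑iodobut‑2‑en‑1‑ol
Conditions: NaBH4, CeCl3·7H2O, MeOH, 0 °C
Reagents that add atoms: none
Why: Luche 1,2‑reduction of the enal leaves the alkene geometry unchanged.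

**Step 14**
Reactants: 23 (2Z)‑2‑iodobut‑2‑en‑1‑ol
Product: 24 tert‑butyl{[(2Z)‑2‑iodobut‑2‑en‑1‑yl]oxy}dimethylsilane
Conditions: TBSCl, imidazole, CH2Cl2, rt
Reagents that add atoms: tert‑butyldimethylsilyl chloride, CC(C)(C)[Si](C)(C)Cl
Why: Standard silylation of the primary alcohol.

**Step 15**
Reactants: 24 tert‑butyl{[(2Z)‑2‑iodobut‑2‑en‑1‑yl]oxy}dimethylsilane
Product: 26 (2Z)‑2‑{[(tert‑butyldimethylsilyl)oxy]methyl}but‑2‑enoic acid, via vinyllithium 25 (not isolated)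
Conditions: t‑BuLi (2.1 equiv), Et2O, −78 °C; then CO2; dilute HCl to pH 4
Reagents that add atoms: carbon dioxide, O=C=O
Why: Iodine–lithium exchange and carboxylation both proceed with retention at the vinyl carbon, so the carboxyl group ends cis to the methyl group (sarracinate geometry).

**Step 16**
Reactants: 20 (6R,7R,8S)‑15‑hydroxy‑6‑(triethylsilyloxy)germacra‑1(10)E,4,11(13)‑trien‑12,8‑olide; 26 (2Z)‑2‑{[(tert‑butyldimethylsilyl)oxy]methyl}but‑2‑enoic acid
Product: 28 (6R,7R,8S)‑15‑{[(2Z)‑2‑{[(tert‑butyldimethylsilyl)oxy]methyl}but‑2‑enoyl]oxy}‑6‑(triethylsilyloxy)germacra‑1(10)E,4,11(13)‑trien‑12,8‑olide, via acid chloride 27 (not isolated)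
Conditions: 26, 1‑chloro‑N,N,2‑trimethylprop‑1‑en‑1‑amine, CH2Cl2, 0 °C; then 20, pyridine, 0 °C → rt
Reagents that add atoms: none
Why: The alpha‑chloroenamine (Ghosez reagent) forms the acid chloride under neutral conditions, avoiding Z‑to‑E isomerisation of the angelate‑type acid, and the chloride then acylates the primary allylic alcohol.

**Step 17**
Reactants: 28 (6R,7R,8S)‑15‑{[(2Z)‑2‑{[(tert‑butyldimethylsilyl)oxy]methyl}but‑2‑enoyl]oxy}‑6‑(triethylsilyloxy)germacra‑1(10)E,4,11(13)‑trien‑12,8‑olide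
Product: 29 (6R,7S,8S)‑6‑hydroxy‑15‑{[(2Z)‑2‑(hydroxymethyl)but‑2‑enoyl]oxy}germacra‑1(10)E,4,11(13)‑trien‑12,8‑olide (CNP0234544.2)
Conditions: HF·pyridine, pyridine, THF, 0 °C → rt
Reagents that add atoms: none
Why: Buffered fluoride cleaves both silyl ethers without opening or transposing the lactone or adding to the alpha‑methylene group.

**Compound list**
1 | but‑3‑yn‑1‑ol | C#CCCO | starting material
2 | bromoethene (vinyl bromide) | C=CBr | starting material
3 | (E)‑alkenyl(dimethyl)alane of 1, hydroxyl as its dimethylaluminium alkoxide (formed in the flask) | C[Al](C)/C=C(\C)CCO[Al](C)C | intermediate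
4 | (3E)‑3‑methylhexa‑3,5‑dien‑1‑ol | OCC/C(C)=C/C=C | intermediate
5 | but‑2‑yne‑1,4‑diol | OCC#CCO | starting material
6 | 4‑[(4‑methoxyphenyl)methoxy]but‑2‑yn‑1‑ol | OCC#CCOCc1ccc(OC)cc1 | intermediate
7 | (2Z)‑3‑iodo‑4‑[(4‑methoxyphenyl)methoxy]but‑2‑en‑1‑ol (I cis to CH2OH) | OC/C=C(\I)COCc1ccc(OC)cc1 | intermediate
8 | 9‑[(3E)‑4‑methyl‑6‑(9‑borabicyclo[3.3.1]nonan‑9‑yloxy)hex‑3‑en‑1‑yl]‑9‑borabicyclo[3.3.1]nonane (formed in the flask) | C1CC2CCCC(C1)B2CC/C=C(\C)CCOB1C2CCCC1CCC2 | intermediate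
9 | (2E,6E)‑3‑{[(4‑methoxyphenyl)methoxy]methyl}‑7‑methylnona‑2,6‑diene‑1,9‑diol (alkyl chain cis to C1 carbinol carbon) | OC/C=C(/COCc1ccc(OC)cc1)CC/C=C(\C)CCO | intermediate
10 | (2E,6E)‑9‑hydroxy‑3‑{[(4‑methoxyphenyl)methoxy]methyl}‑7‑methylnona‑2,6‑dienal | O=C/C=C(/COCc1ccc(OC)cc1)CC/C=C(\C)CCO | intermediate
11 | methyl prop‑2‑ynoate (methyl propiolate) | C#CC(=O)OC | starting material
12 | methyl (4R,5E,9E)‑4,12‑dihydroxy‑6‑{[(4‑methoxyphenyl)methoxy]methyl}‑10‑methyldodeca‑5,9‑dien‑2‑ynoate | COC(=O)C#C[C@H](O)/C=C(/COCc1ccc(OC)cc1)CC/C=C(\C)CCO | intermediate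
13 | methyl (4R,5E,9E)‑6‑{[(4‑methoxyphenyl)methoxy]methyl}‑10‑methyl‑4,12‑bis(triethylsilyloxy)dodeca‑5,9‑dien‑2‑ynoate | COC(=O)C#C[C@H](O[Si](CC)(CC)CC)/C=C(/COCc1ccc(OC)cc1)CC/C=C(\C)CCO[Si](CC)(CC)CC | intermediate
14 | 2‑(iodomethyl)‑4,4,5,5‑tetramethyl‑1,3,2‑dioxaborolane | ICB1OC(C)(C)C(C)(C)O1 | starting material
15 | alpha‑(diisobutylaluminio) enoate from 13, H7 cis to Al (formed in the flask) | COC(=O)/C(=C\[C@H](O[Si](CC)(CC)CC)/C=C(/COCc1ccc(OC)cc1)CC/C=C(\C)CCO[Si](CC)(CC)CC)[Al](CC(C)C)CC(C)C | intermediate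
16 | methyl (2Z,4R,5E,9E)‑6‑{[(4‑methoxyphenyl)methoxy]methyl}‑10‑methyl‑2‑[(4,4,5,5‑tetramethyl‑1,3,2‑dioxaborolan‑2‑yl)methyl]‑4,12‑bis(triethylsilyloxy)dodeca‑2,5,9‑trienoate | COC(=O)/C(CB1OC(C)(C)C(C)(C)O1)=C\[C@H](O[Si](CC)(CC)CC)/C=C(/COCc1ccc(OC)cc1)CC/C=C(\C)CCO[Si](CC)(CC)CC | intermediate
17 | methyl (2Z,4R,5E,9E)‑6‑{[(4‑methoxyphenyl)methoxy]methyl}‑10‑methyl‑12‑oxo‑2‑[(4,4,5,5‑tetramethyl‑1,3,2‑dioxaborolan‑2‑yl)methyl]‑4‑(triethylsilyloxy)dodeca‑2,5,9‑trienoate | COC(=O)/C(CB1OC(C)(C)C(C)(C)O1)=C\[C@H](O[Si](CC)(CC)CC)/C=C(/COCc1ccc(OC)cc1)CC/C=C(\C)CC=O | intermediate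
18 | methyl 2‑[(6R,7R,8S)‑ten‑membered ring]acrylate: seco‑lactone of 19 with O8 as pinacol borate (formed in the flask) | C=C(C(=O)OC)[C@@H]1[C@@H](OB2OC(C)(C)C(C)(C)O2)C/C(C)=C/CC/C(COCc2ccc(OC)cc2)=C\[C@H]1O[Si](CC)(CC)CC | intermediate
19 | (6R,7R,8S)‑15‑[(4‑methoxyphenyl)methoxy]‑6‑(triethylsilyloxy)germacra‑1(10)E,4,11(13)‑trien‑12,8‑olide (C3 cis to C6; 6α‑O, 7α‑H, 8β‑H) | C=C1C(=O)O[C@H]2C/C(C)=C/CC/C(COCc3ccc(OC)cc3)=C\[C@@H](O[Si](CC)(CC)CC)[C@H]12 | intermediate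
20 | (6R,7R,8S)‑15‑hydroxy‑6‑(triethylsilyloxy)germacra‑1(10)E,4,11(13)‑trien‑12,8‑olide | C=C1C(=O)O[C@H]2C/C(C)=C/CC/C(CO)=C\[C@@H](O[Si](CC)(CC)CC)[C@H]12 | intermediate
21 | (E)‑but‑2‑enal (crotonaldehyde) | C/C=C/C=O | starting material
22 | (2Z)‑2‑iodobut‑2‑enal | C/C=C(\I)C=O | intermediate
23 | (2Z)‑2‑iodobut‑2‑en‑1‑ol | C/C=C(\I)CO | intermediate
24 | tert‑butyl{[(2Z)‑2‑iodobut‑2‑en‑1‑yl]oxy}dimethylsilane | C/C=C(\I)CO[Si](C)(C)C(C)(C)C | intermediate
25 | 2‑lithio alkene from 24, Li cis to methyl (formed in the flask) | C/C=C(\[Li])CO[Si](C)(C)C(C)(C)C | intermediate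
26 | (2Z)‑2‑{[(tert‑butyldimethylsilyl)oxy]methyl}but‑2‑enoic acid | C/C=C(\C(=O)O)CO[Si](C)(C)C(C)(C)C | intermediate
27 | (2Z)‑2‑{[(tert‑butyldimethylsilyl)oxy]methyl}but‑2‑enoyl chloride (formed in the flask) | C/C=C(\C(Cl)=O)CO[Si](C)(C)C(C)(C)C | intermediate
28 | (6R,7R,8S)‑15‑{[(2Z)‑2‑{[(tert‑butyldimethylsilyl)oxy]methyl}but‑2‑enoyl]oxy}‑6‑(triethylsilyloxy)germacra‑1(10)E,4,11(13)‑trien‑12,8‑olide | C=C1C(=O)O[C@H]2C/C(C)=C/CC/C(COC(=O)/C(=C\C)CO[Si](C)(C)C(C)(C)C)=C\[C@@H](O[Si](CC)(CC)CC)[C@H]12 | intermediate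
29 | (6R,7S,8S)‑6‑hydroxy‑15‑{[(2Z)‑2‑(hydroxymethyl)but‑2‑enoyl]oxy}germacra‑1(10)E,4,11(13)‑trien‑12,8‑olide | C=C1C(=O)O[C@H]2C/C(C)=C/CC/C(COC(=O)/C(=C\C)CO)=C\[C@@H](O)[C@H]12 | target

**Totals**
Total step count: 17. Longest linear sequence: 12 steps (5 → 6 → 7 → 9 → 10 → 12 → 13 → 16 → 17 → 19 → 20 → 28 → 29).

**Steps most likely to fail, with fallbacks**

Step 10 (ring strain in the doubly cyclic transition state, oligomerisation, and the facial sense relative to C6 are untested). The fallback sets out from allylboronate 16. Oxidation of the C–B bond (NaBO3·4H2O, THF/H2O) gives the allylic alcohol methyl (2Z,4R)‑2‑(hydroxymethyl) trienoate F5. Appel bromination (CBr4, PPh3, 2,6‑lutidine) gives the allylic bromide F6, and direct Swern oxidation of the primary silyl ether gives the bromo aldehyde F7. A Nozaki–Hiyama–Kishi‑type Barbier macrocyclisation (CrCl2, THF, high dilution, then PPTS) then closes the carbocycle and lactone through an equilibrating allylchromium species, which does not depend on alkene geometry, and returns to lactone 19.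

Step 8 (loss of the γ‑silyloxy group from the aluminium allenolate, loss of alkene geometry, or sluggish alkylation). The fallback sets out from ynoate 13. Palladium‑catalysed syn‑hydrostannation (Bu3SnH, Pd(PPh3)4, THF, 0 °C) gives the alpha‑stannyl enoate F3. Iododestannylation (I2, CH2Cl2, 0 °C) gives the alpha‑iodo enoate F4 with retention. Negishi coupling with IZnCH2Bpin (from 14 and zinc dust; Pd2(dba)3, tri(2‑furyl)phosphine, THF) returns to allylboronate 16.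

Step 6 (the free hydroxyl and the β,β‑disubstituted enal may lower conversion or enantiomeric excess; the ligand sense is assumed). The fallback sets out from enal 10. Addition of the lithium acetylide of 11 (LiHMDS, THF, −78 °C) gives the racemic propargylic alcohol F1. MnO2 oxidises only this doubly activated carbinol to the dienyl ynone F2. Corey–Bakshi–Shibata reduction with (R)‑2‑methyl‑CBS‑oxazaborolidine and catecholborane (alkynyl as the small group) returns to the 4R alcohol 12.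

**Further compounds**
F1 | step 6 | methyl (5E,9E)‑4,12‑dihydroxy‑6‑{[(4‑methoxyphenyl)methoxy]methyl}‑10‑methyldodeca‑5,9‑dien‑2‑ynoate, racemic at C4 | COC(=O)C#CC(O)/C=C(/COCc1ccc(OC)cc1)CC/C=C(\C)CCO
F2 | step 6 | methyl (5E,9E)‑12‑hydroxy‑6‑{[(4‑methoxyphenyl)methoxy]methyl}‑10‑methyl‑4‑oxododeca‑5,9‑dien‑2‑ynoate | COC(=O)C#CC(=O)/C=C(/COCc1ccc(OC)cc1)CC/C=C(\C)CCO
F3 | step 8 | methyl (4R)‑2‑(tributylstannyl)‑4,12‑bis(triethylsilyloxy) trienoate, H3 cis to tin, other groups as in 16 | COC(=O)/C(=C\[C@H](O[Si](CC)(CC)CC)/C=C(/COCc1ccc(OC)cc1)CC/C=C(\C)CCO[Si](CC)(CC)CC)[Sn](CCCC)(CCCC)CCCC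
F4 | step 8 | methyl (4R)‑2‑iodo‑4,12‑bis(triethylsilyloxy) trienoate, H3 cis to iodine, other groups as in 16 | COC(=O)/C(I)=C\[C@H](O[Si](CC)(CC)CC)/C=C(/COCc1ccc(OC)cc1)CC/C=C(\C)CCO[Si](CC)(CC)CC
F5 | step 10 | methyl (4R)‑2‑(hydroxymethyl)‑4,12‑bis(triethylsilyloxy) trienoate, C4 cis to the ester, other groups as in 16 | COC(=O)/C(CO)=C\[C@H](O[Si](CC)(CC)CC)/C=C(/COCc1ccc(OC)cc1)CC/C=C(\C)CCO[Si](CC)(CC)CC
F6 | step 10 | methyl (4R)‑2‑(bromomethyl)‑4,12‑bis(triethylsilyloxy) trienoate, C4 cis to the ester | COC(=O)/C(CBr)=C\[C@H](O[Si](CC)(CC)CC)/C=C(/COCc1ccc(OC)cc1)CC/C=C(\C)CCO[Si](CC)(CC)CC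
F7 | step 10 | methyl (4R)‑2‑(bromomethyl)‑12‑oxo‑4‑(triethylsilyloxy) trienoate, C4 cis to the ester | COC(=O)/C(CBr)=C\[C@H](O[Si](CC)(CC)CC)/C=C(/COCc1ccc(OC)cc1)CC/C=C(\C)CC=O
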